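## Retrosynthetic overview

1. Target 17 ⇒ acyclic (Z)-allylic bromide 13. A sulfonium ylide at C6 adds to the C1 ketone and the betaine closes, so the cyclohexene (C1–C6 bond) and the oxirane (C6–O bond) form together in the last operation.
2. 13 ⇒ silyl ether 12 (OTBS → Br) ⇒ alkyne 11 (Lindlar reduction gives the Z-alkene that ring closure needs).
3. α-Benzoyloxy ketone 11 ⇒ terminal alkene 8 (dihydroxylation, primary benzoylation, oxidation).
4. syn-Methoxy alcohol 7 (C2/C3 of the target) ⇒ ynal 3 + allyl methyl ether 4 by (Z)-γ-methoxyallylboration; 3 ⇒ silyl propargyl ether 1 + DMF.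
5. Ring order: no ring is made before step 9; carbocycle and epoxide form simultaneously, and the two phenyl rings are bought as benzoyl chloride.

Assumption: the methoxyallylborane made from (−)-Ipc2BOMe (from (+)-α-pinene) attacks the same aldehyde face as the parent allylborane from that borinate (the one that gives (S)-1-phenylbut-3-en-1-ol from benzaldehyde). C1–C7 in the text are target positions (C1 = quaternary epoxide carbon, C6 = epoxide CH, C7 = CH2OBz).

## Route

**Step 1**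
Reactants: 1 tert-butyldimethyl(prop-2-yn-1-yloxy)silane
Product: 3 4-[(tert-butyldimethylsilyl)oxy]but-2-ynal, via lithium acetylide 2 (not isolated)
Conditions: n-BuLi (1.05 equiv), THF, −78 °C; DMF (2 equiv), −78 → 0 °C; reverse quench into cold 10% aq. KH2PO4
Reagents that add atoms: N,N-dimethylformamide `CN(C)C=O`
Why: Deprotonation of the terminal alkyne and formylation of the acetylide with DMF (Bouveault-type formylation); the buffered reverse quench releases the ynal without conjugate addition of dimethylamine; no stereocentre.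

**Step 2**
Reactants: 3 4-[(tert-butyldimethylsilyl)oxy]but-2-ynal; 4 allyl methyl ether (3-methoxyprop-1-ene)
Product: 7 (3R,4R)-7-[(tert-butyldimethylsilyl)oxy]-3-methoxyhept-1-en-5-yn-4-ol, via methoxyallylborane 5 (not isolated), via borinate ester 6 (not isolated)
Conditions: 4, s-BuLi, THF, −78 °C; (−)-Ipc2BOMe, −78 °C; BF3·OEt2; then 3, −78 °C, 3 h; NaOH, H2O2, 0 °C → rt
Reagents that add atoms: none
Why: Brown (Z)-γ-methoxyallylboration: the Z-allylborane reacts through a chair Zimmerman–Traxler transition state, so the OMe and OH centres come out syn (threo), and the Ipc groups from (+)-α-pinene select the aldehyde face that gives (3R,4R); these two centres become C2 and C3 of the target.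

**Step 3**
Reactants: 7 (3R,4R)-7-[(tert-butyldimethylsilyl)oxy]-3-methoxyhept-1-en-5-yn-4-ol
Product: 8 (3R,4R)-7-[(tert-butyldimethylsilyl)oxy]-3-methoxyhept-1-en-5-yn-4-yl benzoate
Conditions: BzCl (1.2 equiv), pyridine, DMAP (cat.), CH2Cl2, 0 °C → rt
Reagents that add atoms: benzoyl chloride `O=C(Cl)c1ccccc1`
Why: DMAP-catalysed esterification of the only free hydroxyl; the C–O bond of the stereocentre is not broken.

**Step 4**
Reactants: 8 (3R,4R)-7-[(tert-butyldimethylsilyl)oxy]-3-methoxyhept-1-en-5-yn-4-yl benzoate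
Product: 9 (2RS,3R,4R)-7-[(tert-butyldimethylsilyl)oxy]-1,2-dihydroxy-3-methoxyhept-5-yn-4-yl benzoate
Conditions: OsO4 (2 mol %), NMO (1.5 equiv), acetone/H2O 8:1, rt
Reagents that add atoms: N-methylmorpholine N-oxide `C[N+]1([O-])CCOCC1`; water `O`
Why: Upjohn dihydroxylation: OsO4 adds [3+2] to the terminal alkene while the internal alkyne is inert; the new carbinol centre is formed as a mixture of epimers and is erased in step 6.

**Step 5**
Reactants: 9 (2RS,3R,4R)-7-[(tert-butyldimethylsilyl)oxy]-1,2-dihydroxy-3-methoxyhept-5-yn-4-yl benzoate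
Product: 10 (2RS,3R,4R)-7-[(tert-butyldimethylsilyl)oxy]-2-hydroxy-3-methoxyhept-5-yne-1,4-diyl dibenzoate
Conditions: BzCl (1.05 equiv), 2,4,6-collidine, CH2Cl2, −78 → −30 °C
Reagents that add atoms: benzoyl chloride `O=C(Cl)c1ccccc1`
Why: Kinetically selective acylation of the primary hydroxyl of the 1,2-diol with a hindered base at low temperature; no stereocentre is affected.

**Step 6**
Reactants: 10 (2RS,3R,4R)-7-[(tert-butyldimethylsilyl)oxy]-2-hydroxy-3-methoxyhept-5-yne-1,4-diyl dibenzoate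
Product: 11 (3S,4R)-7-[(tert-butyldimethylsilyl)oxy]-3-methoxy-2-oxohept-5-yne-1,4-diyl dibenzoate
Conditions: Dess–Martin periodinane (1.5 equiv), CH2Cl2, 0 °C → rt
Reagents that add atoms: none
Why: Dess–Martin oxidation under neutral, non-enolising conditions converts both epimers into one α-benzoyloxy ketone without epimerising the adjacent OMe centre (the descriptor changes from R to S only through CIP priorities).

**Step 7**
Reactants: 11 (3S,4R)-7-[(tert-butyldimethylsilyl)oxy]-3-methoxy-2-oxohept-5-yne-1,4-diyl dibenzoate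
Product: 12 (3S,4R,5Z)-7-[(tert-butyldimethylsilyl)oxy]-3-methoxy-2-oxohept-5-ene-1,4-diyl dibenzoate
Conditions: H2 (1 atm), Lindlar catalyst, quinoline, EtOAc, rt
Reagents that add atoms: none
Why: Lindlar semihydrogenation: syn delivery of H2 on poisoned Pd gives the (Z)-alkene that lets C6 reach C1; ketone, esters and silyl ether are untouched.

**Step 8**
Reactants: 12 (3S,4R,5Z)-7-[(tert-butyldimethylsilyl)oxy]-3-methoxy-2-oxohept-5-ene-1,4-diyl dibenzoate
Product: 13 (3S,4R,5Z)-7-bromo-3-methoxy-2-oxohept-5-ene-1,4-diyl dibenzoate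
Conditions: Ph3PBr2 (1.3 equiv), CH2Cl2, 0 °C → rt
Reagents that add atoms: dibromotriphenylphosphorane `BrP(Br)(c1ccccc1)(c1ccccc1)c1ccccc1`
Why: Direct silyl ether to bromide conversion: the silyl ether oxygen is activated as an oxyphosphonium and bromide displaces it by SN2 at the primary allylic carbon, keeping the Z geometry; benzoates and ketone do not react.

**Step 9**
Reactants: 13 (3S,4R,5Z)-7-bromo-3-methoxy-2-oxohept-5-ene-1,4-diyl dibenzoate
Product: 17 [(1R,2S,3R,6R)-3-(benzoyloxy)-2-methoxy-7-oxabicyclo[4.1.0]hept-4-en-1-yl]methyl benzoate, via sulfonium bromide 14 (not isolated), via sulfonium ylide 15 (not isolated), via betaine 16 (not isolated)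
Conditions: tetrahydrothiophene (3 equiv), MeCN, rt; then dilute to 0.01 M, Cs2CO3 (1.5 equiv), −20 → 0 °C
Reagents that add atoms: none
Why: Proposed new method: tetrahydrothiophene is S-alkylated by the primary allylic bromide to give 14, whose allylic S–CH2 protons are far more acidic than the ketone α-protons, so carbonate forms ylide 15 selectively; the Z-alkene holds the ylide carbon next to the doubly α-oxygenated, highly electrophilic ketone, and it adds 6-exo through a half-chair with CH2OBz, OMe and OBz all (pseudo)equatorial and the forming C–C bond anti to the C2–OMe bond (Felkin–Anh type); the resulting betaine 16 has C1–O⁻ and C6–S⁺ trans-diaxial and closes by intramolecular SN2 with inversion at C6 to the cis-fused oxirane on the OMe face, so C1 and C6 are set by the C2/C3 diad; the closest known reaction is the Corey–Chaykovsky epoxidation in its intramolecular allylic-ylide form, as in the ring-closing half of the tandem Michael addition/ylide epoxidation of crotonate-derived sulfonium ylides that gives cyclohexadiene epoxides.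

## Compound list

```
1 | tert-butyldimethyl(prop-2-yn-1-yloxy)silane | C#CCO[Si](C)(C)C(C)(C)C | starting material
2 | {3-[(tert-butyldimethylsilyl)oxy]prop-1-yn-1-yl}lithium (lithium acetylide) | [Li]C#CCO[Si](C)(C)C(C)(C)C | intermediate
3 | 4-[(tert-butyldimethylsilyl)oxy]but-2-ynal | O=CC#CCO[Si](C)(C)C(C)(C)C | intermediate
4 | allyl methyl ether (3-methoxyprop-1-ene) | C=CCOC | starting material
5 | [(2Z)-3-methoxyprop-2-en-1-yl]bis[(1R,2S,3R,5R)-2,6,6-trimethylbicyclo[3.1.1]heptan-3-yl]borane (methoxyallylborane) | CO/C=C\CB([C@@H]1C[C@@H]2C[C@H]([C@H]1C)C2(C)C)[C@@H]1C[C@@H]2C[C@H]([C@H]1C)C2(C)C | intermediate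
6 | (3R,4R)-7-[(tert-butyldimethylsilyl)oxy]-3-methoxyhept-1-en-5-yn-4-yl bis[(1R,2S,3R,5R)-isopinocampheyl]borinate (borinate ester) | C=C[C@@H](OC)[C@H](OB([C@@H]1C[C@@H]2C[C@H]([C@H]1C)C2(C)C)[C@@H]1C[C@@H]2C[C@H]([C@H]1C)C2(C)C)C#CCO[Si](C)(C)C(C)(C)C | intermediate
7 | (3R,4R)-7-[(tert-butyldimethylsilyl)oxy]-3-methoxyhept-1-en-5-yn-4-ol | C=C[C@@H](OC)[C@H](O)C#CCO[Si](C)(C)C(C)(C)C | intermediate
8 | (3R,4R)-7-[(tert-butyldimethylsilyl)oxy]-3-methoxyhept-1-en-5-yn-4-yl benzoate | C=C[C@@H](OC)[C@H](OC(=O)c1ccccc1)C#CCO[Si](C)(C)C(C)(C)C | intermediate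
9 | (2RS,3R,4R)-7-[(tert-butyldimethylsilyl)oxy]-1,2-dihydroxy-3-methoxyhept-5-yn-4-yl benzoate (mixture of C-2 epimers) | OCC(O)[C@@H](OC)[C@H](OC(=O)c1ccccc1)C#CCO[Si](C)(C)C(C)(C)C | intermediate
10 | (2RS,3R,4R)-7-[(tert-butyldimethylsilyl)oxy]-2-hydroxy-3-methoxyhept-5-yne-1,4-diyl dibenzoate (mixture of C-2 epimers) | O=C(OCC(O)[C@@H](OC)[C@H](OC(=O)c1ccccc1)C#CCO[Si](C)(C)C(C)(C)C)c1ccccc1 | intermediate
11 | (3S,4R)-7-[(tert-butyldimethylsilyl)oxy]-3-methoxy-2-oxohept-5-yne-1,4-diyl dibenzoate | O=C(OCC(=O)[C@@H](OC)[C@H](OC(=O)c1ccccc1)C#CCO[Si](C)(C)C(C)(C)C)c1ccccc1 | intermediate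
12 | (3S,4R,5Z)-7-[(tert-butyldimethylsilyl)oxy]-3-methoxy-2-oxohept-5-ene-1,4-diyl dibenzoate | O=C(OCC(=O)[C@@H](OC)[C@H](OC(=O)c1ccccc1)/C=C\CO[Si](C)(C)C(C)(C)C)c1ccccc1 | intermediate
13 | (3S,4R,5Z)-7-bromo-3-methoxy-2-oxohept-5-ene-1,4-diyl dibenzoate | O=C(OCC(=O)[C@@H](OC)[C@H](OC(=O)c1ccccc1)/C=C\CBr)c1ccccc1 | intermediate
14 | 1-[(2Z,4R,5S)-4,7-bis(benzoyloxy)-5-methoxy-6-oxohept-2-en-1-yl]thiolan-1-ium bromide (sulfonium bromide) | O=C(OCC(=O)[C@@H](OC)[C@H](OC(=O)c1ccccc1)/C=C\C[S+]1CCCC1)c1ccccc1.[Br-] | intermediate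
15 | thiolanium ylide of 14, carbanion at the S-bearing allylic carbon (sulfonium ylide) | O=C(OCC(=O)[C@@H](OC)[C@H](OC(=O)c1ccccc1)\C=C/[CH-][S+]1CCCC1)c1ccccc1 | intermediate
16 | (1S,2S,3R,6S)-3-(benzoyloxy)-1-[(benzoyloxy)methyl]-2-methoxy-6-(thiolan-1-ium-1-yl)cyclohex-4-en-1-olate (betaine; O⁻ cis to OMe, S⁺ trans to O⁻) | [O-][C@@]1(COC(=O)c2ccccc2)[C@@H](OC)[C@H](OC(=O)c2ccccc2)C=C[C@@H]1[S+]1CCCC1 | intermediate
17 | [(1R,2S,3R,6R)-3-(benzoyloxy)-2-methoxy-7-oxabicyclo[4.1.0]hept-4-en-1-yl]methyl benzoate | CO[C@H]1[C@H](OC(=O)c2ccccc2)C=C[C@H]2O[C@]21COC(=O)c1ccccc1 | target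
```

## Step count and risk

Total step count: 9. Longest linear sequence: 9 steps (1 → 17); allyl methyl ether 4 enters at step 2 without steps of its own.

**Step 9 (ylide epoxy-annulation).** The allylic ylide 15 carries negative charge at C4 next to the C3 benzoate, so 1,4-elimination of benzoate (or its loss and re-addition with scrambling of C3) can compete with ring closure; enolisation of the ketone toward C2 with β-elimination is a second leak. The fallback closes the rings on a substrate whose C3 oxygen is a non-leaving silyl ether and puts the benzoate on last. It sets out from alcohol 7 and returns at 17.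
- TBDPSCl/imidazole gives (3R,4R)-7-[(tert-butyldimethylsilyl)oxy]-4-[(tert-butyldiphenylsilyl)oxy]-3-methoxyhept-1-en-5-yne F1.
- OsO4/NMO gives the diol F2, BzCl/collidine the primary benzoate F3, Dess–Martin oxidation the ketone F4, and Lindlar reduction the (Z)-alkene F5.
- Ph3PBr2, which cleaves the primary TBS ether much faster than the secondary TBDPS ether, gives the allylic bromide F6.
- Tetrahydrothiophene then Cs2CO3 closes F6 to the silyl-protected epoxycyclohexene F7.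
- AcOH-buffered TBAF frees the C3 alcohol F8, and BzCl/pyridine gives 17.

**Step 2 (methoxyallylboration of an ynal).** The whole absolute and relative configuration rests on this step; the enantiomeric excess or the facial sense with the alkynyl aldehyde may fall short. The fallback uses auxiliary control instead of reagent control. It sets out from ynal 3 and returns at 7.
- (S)-4-Benzyl-3-(2-methoxyacetyl)oxazolidin-2-one F9 is made from (S)-4-benzyloxazolidin-2-one, n-BuLi and methoxyacetyl chloride.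
- Its Bu2BOTf/Et3N boron enolate adds to 3 to give the Evans syn aldol adduct (4S)-4-benzyl-3-[(2S,3R)-6-[(tert-butyldimethylsilyl)oxy]-3-hydroxy-2-methoxyhex-4-ynoyl]oxazolidin-2-one F10.
- LiBH4 removes the auxiliary to give (2R,3R)-6-[(tert-butyldimethylsilyl)oxy]-2-methoxyhex-4-yne-1,3-diol F11.
- TEMPO/PhI(OAc)2 oxidises only the primary alcohol to (2S,3R)-6-[(tert-butyldimethylsilyl)oxy]-3-hydroxy-2-methoxyhex-4-ynal F12.
- Wittig methylenation with Ph3P=CH2 (2.2 equiv, −78 → 0 °C) gives 7.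

**Step 8 (silyl ether to allylic bromide).** The (Z)-allylic bromide may isomerise to E or suffer SN2′ attack under Ph3PBr2/HBr, and only the Z isomer can cyclise. The fallback avoids any allylic bromide. It sets out from 12 and returns at ylide 15 (then 16 → 17 as in step 9).
- HF·pyridine removes the TBS group to give (3S,4R,5Z)-7-hydroxy-3-methoxy-2-oxohept-5-ene-1,4-diyl dibenzoate F13.
- Ms2O/2,6-lutidine at −20 °C gives the mesylate F14.
- Tetrahydrothiophene displaces the mesylate to give the sulfonium mesylate F15.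
- Cs2CO3 deprotonates F15 to ylide 15.

## Further compounds

```
F1 | step 9 | (3R,4R)-7-[(tert-butyldimethylsilyl)oxy]-4-[(tert-butyldiphenylsilyl)oxy]-3-methoxyhept-1-en-5-yne | C=C[C@@H](OC)[C@H](O[Si](c1ccccc1)(c1ccccc1)C(C)(C)C)C#CCO[Si](C)(C)C(C)(C)C
F2 | step 9 | (2RS,3R,4R)-7-[(tert-butyldimethylsilyl)oxy]-4-[(tert-butyldiphenylsilyl)oxy]-3-methoxyhept-5-yne-1,2-diol | OCC(O)[C@@H](OC)[C@H](O[Si](c1ccccc1)(c1ccccc1)C(C)(C)C)C#CCO[Si](C)(C)C(C)(C)C
F3 | step 9 | (2RS,3R,4R)-7-[(tert-butyldimethylsilyl)oxy]-4-[(tert-butyldiphenylsilyl)oxy]-2-hydroxy-3-methoxyhept-5-yn-1-yl benzoate | O=C(OCC(O)[C@@H](OC)[C@H](O[Si](c1ccccc1)(c1ccccc1)C(C)(C)C)C#CCO[Si](C)(C)C(C)(C)C)c1ccccc1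
F4 | step 9 | (3S,4R)-7-[(tert-butyldimethylsilyl)oxy]-4-[(tert-butyldiphenylsilyl)oxy]-3-methoxy-2-oxohept-5-yn-1-yl benzoate | O=C(OCC(=O)[C@@H](OC)[C@H](O[Si](c1ccccc1)(c1ccccc1)C(C)(C)C)C#CCO[Si](C)(C)C(C)(C)C)c1ccccc1
F5 | step 9 | (3S,4R,5Z)-7-[(tert-butyldimethylsilyl)oxy]-4-[(tert-butyldiphenylsilyl)oxy]-3-methoxy-2-oxohept-5-en-1-yl benzoate | O=C(OCC(=O)[C@@H](OC)[C@H](O[Si](c1ccccc1)(c1ccccc1)C(C)(C)C)/C=C\CO[Si](C)(C)C(C)(C)C)c1ccccc1
F6 | step 9 | (3S,4R,5Z)-7-bromo-4-[(tert-butyldiphenylsilyl)oxy]-3-methoxy-2-oxohept-5-en-1-yl benzoate | O=C(OCC(=O)[C@@H](OC)[C@H](O[Si](c1ccccc1)(c1ccccc1)C(C)(C)C)/C=C\CBr)c1ccccc1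
F7 | step 9 | {(1R,2S,3R,6R)-3-[(tert-butyldiphenylsilyl)oxy]-2-methoxy-7-oxabicyclo[4.1.0]hept-4-en-1-yl}methyl benzoate | CO[C@H]1[C@H](O[Si](c2ccccc2)(c2ccccc2)C(C)(C)C)C=C[C@H]2O[C@]21COC(=O)c1ccccc1
F8 | step 9 | [(1R,2S,3R,6R)-3-hydroxy-2-methoxy-7-oxabicyclo[4.1.0]hept-4-en-1-yl]methyl benzoate | CO[C@H]1[C@H](O)C=C[C@H]2O[C@]21COC(=O)c1ccccc1
F9 | step 2 | (S)-4-benzyl-3-(2-methoxyacetyl)oxazolidin-2-one | COCC(=O)N1[C@@H](Cc2ccccc2)COC1=O
F10 | step 2 | (4S)-4-benzyl-3-[(2S,3R)-6-[(tert-butyldimethylsilyl)oxy]-3-hydroxy-2-methoxyhex-4-ynoyl]oxazolidin-2-one | CO[C@@H]([C@H](O)C#CCO[Si](C)(C)C(C)(C)C)C(=O)N1[C@@H](Cc2ccccc2)COC1=O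
F11 | step 2 | (2R,3R)-6-[(tert-butyldimethylsilyl)oxy]-2-methoxyhex-4-yne-1,3-diol | CO[C@@H]([C@H](O)C#CCO[Si](C)(C)C(C)(C)C)CO
F12 | step 2 | (2S,3R)-6-[(tert-butyldimethylsilyl)oxy]-3-hydroxy-2-methoxyhex-4-ynal | CO[C@@H]([C@H](O)C#CCO[Si](C)(C)C(C)(C)C)C=O
F13 | step 8 | (3S,4R,5Z)-7-hydroxy-3-methoxy-2-oxohept-5-ene-1,4-diyl dibenzoate | O=C(OCC(=O)[C@@H](OC)[C@H](OC(=O)c1ccccc1)/C=C\CO)c1ccccc1
F14 | step 8 | (3S,4R,5Z)-3-methoxy-7-[(methylsulfonyl)oxy]-2-oxohept-5-ene-1,4-diyl dibenzoate | O=C(OCC(=O)[C@@H](OC)[C@H](OC(=O)c1ccccc1)/C=C\COS(C)(=O)=O)c1ccccc1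
F15 | step 8 | 1-[(2Z,4R,5S)-4,7-bis(benzoyloxy)-5-methoxy-6-oxohept-2-en-1-yl]thiolan-1-ium methanesulfonate | O=C(OCC(=O)[C@@H](OC)[C@H](OC(=O)c1ccccc1)/C=C\C[S+]1CCCC1)c1ccccc1.CS(=O)(=O)[O-]
```
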